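## Retrosynthetic overview
1. The enone Cα=Cβ bond is cut by a Claisen–Schmidt disconnection into 4-hydroxy-3-prenylacetophenone and 3,4-dihydroxy-2-methoxybenzaldehyde. This coupling is run last, without protecting groups.
2. The key disconnection is the O2–CH3 bond of the aldehyde, leading back to 2,3,4-trihydroxybenzaldehyde and methanol. The site is chosen by a transient 3,4-boronate in one pot.
3. The aryl–prenyl bond leads back to 4-hydroxyacetophenone and prenyl bromide (ortho C-alkylation of the phenoxide).
4. No ring is built, because both benzene rings are bought. Only a temporary dioxaborole ring is closed and opened again within the key step.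

Assumption: licochalcone D has no stereocentre, so "single enantiomer" reduces to delivering the single (E)-alkene isomer drawn.

## Route

Step 1
Reactants: 1 4-hydroxyacetophenone; 2 prenyl bromide (1-bromo-3-methylbut-2-ene)
Product: 4 1-[4-hydroxy-3-(3-methylbut-2-en-1-yl)phenyl]ethan-1-one, via sodium 4-acetylphenolate 3 (not isolated)
Conditions: NaH (1.0 equiv), PhMe, 0 °C → rt; then 2 (1.0 equiv), rt → 50 °C, 16 h
Reagents that add atoms: none
Why: This is an ortho-selective phenoxide C-alkylation (Claisen-type C-allylation) in which the undissolved sodium ion pair in toluene shields oxygen and bridges to the leaving bromide, so the ortho carbon attacks the primary end of 2 by SN2 without allylic transposition and rearomatisation gives the o-prenylphenol, as known for 4-hydroxybenzoates, with the O-prenyl ether as a separable by-product.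

Step 2
Reactants: 5 2,3,4-trihydroxybenzaldehyde; 6 phenylboronic acid
Product: 9 3,4-dihydroxy-2-methoxybenzaldehyde, via hydroxy-boronate 7 (not isolated), via methoxy-boronate 8 (not isolated)
Conditions: 6 (1.0 equiv), PhMe, Dean–Stark reflux, 2 h; cool; PPh3, MeOH, DIAD (1.05 equiv each), 0 °C → rt, 3 h; pinacol (1.5 equiv), rt, 1 h
Reagents that add atoms: methanol, CO
Why: Proposed new method: under anhydrous, base-free conditions the reversible esterification with 6 should settle on the 3,4-diol because only that isomer keeps the resonance-assisted O2–H···O=CH hydrogen bond, so the single remaining acidic OH (pKa about 8) is the only pronucleophile for PPh3/DIAD/MeOH and attacks MeO–PPh3+ by SN2 to form the O2–CH3 bond, while the absence of hydroxide or carbonate removes the nucleophile needed to open a B–O bond and so avoids the boron shift that sends the aqueous borax/Me2SO4 methylation of 5 to O-4, the mask also shields the catechol from oxidation by DIAD, and pinacol finally takes the boron off; the closest known reaction types are the Mitsunobu etherification of salicylaldehydes and transient boronic-ester masking of cis-diols in site-selective carbohydrate functionalisation.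

Step 3
Reactants: 4 1-[4-hydroxy-3-(3-methylbut-2-en-1-yl)phenyl]ethan-1-one; 9 3,4-dihydroxy-2-methoxybenzaldehyde
Product: 11 licochalcone D, via aldol adduct 10 (not isolated)
Conditions: HCl (1.25 M in EtOH), Ar, 0 °C → rt, 12–24 h
Reagents that add atoms: none
Why: In this acid-catalysed Claisen–Schmidt (crossed aldol) condensation the enol of 4 adds to protonated 9, the p-hydroxy/o-methoxy-stabilised benzylic carbinol 10 loses water by E1 to give the conjugated and thermodynamically preferred (E)-enone, and acid rather than base keeps the phenols un-ionised, so the aldehyde stays electrophilic, the catechol is not air-oxidised, and the prenyl group tolerates about 1 M ethanolic HCl at or below rt.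

## Compound list
1 | 4-hydroxyacetophenone | CC(=O)c1ccc(O)cc1 | starting material
2 | prenyl bromide (1-bromo-3-methylbut-2-ene) | CC(C)=CCBr | starting material
3 | sodium 4-acetylphenolate | CC(=O)c1ccc([O-])cc1.[Na+] | intermediate
4 | 1-[4-hydroxy-3-(3-methylbut-2-en-1-yl)phenyl]ethan-1-one | CC(=O)c1ccc(O)c(CC=C(C)C)c1 | intermediate
5 | 2,3,4-trihydroxybenzaldehyde | O=Cc1ccc(O)c(O)c1O | starting material
6 | phenylboronic acid (transient mask) | OB(O)c1ccccc1 | starting material
7 | 4-hydroxy-2-phenyl-1,3,2-benzodioxaborole-5-carbaldehyde (hydroxy-boronate) | O=Cc1ccc2OB(c3ccccc3)Oc2c1O | intermediate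
8 | 4-methoxy-2-phenyl-1,3,2-benzodioxaborole-5-carbaldehyde (methoxy-boronate) | COc1c(C=O)ccc2OB(c3ccccc3)Oc12 | intermediate
9 | 3,4-dihydroxy-2-methoxybenzaldehyde | COc1c(C=O)ccc(O)c1O | intermediate
10 | 3-(3,4-dihydroxy-2-methoxyphenyl)-3-hydroxy-1-[4-hydroxy-3-(3-methylbut-2-en-1-yl)phenyl]propan-1-one (racemic, transient) | COc1c(C(O)CC(=O)c2ccc(O)c(CC=C(C)C)c2)ccc(O)c1O | intermediate
11 | licochalcone D, (E)-3-(3,4-dihydroxy-2-methoxyphenyl)-1-[4-hydroxy-3-(3-methylbut-2-en-1-yl)phenyl]prop-2-en-1-one | COc1c(/C=C/C(=O)c2ccc(O)c(CC=C(C)C)c2)ccc(O)c1O | target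

## Step count
Total steps: 3. Longest linear sequence: 2 (1 → 4 → 11, or 5 → 9 → 11).

## Three steps most likely to fail

**Step 2 (proposed new step).**
- Boron may move to O2/O3 once the phenoxide ion pair forms, or methanol may open the boronate. Either would give the 4-O-methyl isomer or dimethyl ethers.
- The flanked, chelated 2-OH may also react slowly.
- The outcome is easy to check: 9 shows no chelated OH near δ 11 and shows an OMe/CHO NOE.

The fallback uses known chemistry and replaces the labile mask with a fixed covalent one. It sets out from 5. Heating 5 with dichlorodiphenylmethane (Ph2O, 170 °C) bridges the two non-chelated oxygens. This gives 4-hydroxy-2,2-diphenyl-1,3-benzodioxole-5-carbaldehyde F1. MeI/K2CO3 in DMF then gives 4-methoxy-2,2-diphenyl-1,3-benzodioxole-5-carbaldehyde F2. AcOH/H2O (4:1) at reflux hydrolyses the ketal, and the fallback comes back to the route at 9. It costs two extra steps.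

**Step 3.**
- A day in ethanolic HCl may add HCl to the prenyl alkene or close it onto the neighbouring phenol to a 2,2-dimethylchroman.
- The electron-rich aldehyde may condense slowly.

The fallback switches to a protected, enolate-based condensation and sets out from 4 and 9. MOMCl/iPr2NEt in CH2Cl2 converts 4 into 1-[4-(methoxymethoxy)-3-(3-methylbut-2-en-1-yl)phenyl]ethan-1-one F3. The same conditions convert 9 into 2-methoxy-3,4-bis(methoxymethoxy)benzaldehyde F4. KOH in EtOH/H2O at rt joins them to (E)-3-[2-methoxy-3,4-bis(methoxymethoxy)phenyl]-1-[4-(methoxymethoxy)-3-(3-methylbut-2-en-1-yl)phenyl]prop-2-en-1-one F5. A short exposure (under 1 h) to HCl in MeOH at rt removes the three MOM groups, and the fallback comes back to the route at 11.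

**Step 1.**
- O-alkylation and 3,5-diprenylation compete with the wanted reaction.
- The acyl group lowers the carbon nucleophilicity of the phenoxide, so only a moderate yield is expected.

The fallback replaces the phenoxide alkylation with a cross-coupling and sets out from 1. NIS with catalytic TFA in MeCN gives 1-(4-hydroxy-3-iodophenyl)ethan-1-one F6. A linear-selective Pd/biarylphosphine Suzuki–Miyaura coupling with prenylboronic acid pinacol ester (K3PO4, THF/H2O, 40–60 °C) then comes back to the route at 4.

## Further compounds
F1 | step 2 | 4-hydroxy-2,2-diphenyl-1,3-benzodioxole-5-carbaldehyde | O=Cc1ccc2OC(c3ccccc3)(c3ccccc3)Oc2c1O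
F2 | step 2 | 4-methoxy-2,2-diphenyl-1,3-benzodioxole-5-carbaldehyde | COc1c(C=O)ccc2OC(c3ccccc3)(c3ccccc3)Oc12
F3 | step 3 | 1-[4-(methoxymethoxy)-3-(3-methylbut-2-en-1-yl)phenyl]ethan-1-one | CC(=O)c1ccc(OCOC)c(CC=C(C)C)c1
F4 | step 3 | 2-methoxy-3,4-bis(methoxymethoxy)benzaldehyde | COCOc1ccc(C=O)c(OC)c1OCOC
F5 | step 3 | (E)-3-[2-methoxy-3,4-bis(methoxymethoxy)phenyl]-1-[4-(methoxymethoxy)-3-(3-methylbut-2-en-1-yl)phenyl]prop-2-en-1-one | COCOc1ccc(/C=C/C(=O)c2ccc(OCOC)c(CC=C(C)C)c2)c(OC)c1OCOC
F6 | step 1 | 1-(4-hydroxy-3-iodophenyl)ethan-1-one | CC(=O)c1ccc(O)c(I)c1
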